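**Retrosynthetic overview**

1. Target 39 ⇐ tris-silyl ether 38 ⇐ seco ester 36. The 28-membered ring (the only ring, formed last) is closed through the C6–C7 C(sp3)–C(sp3) bond, with C7 as a primary alkyl-9-BBN made from the terminal C7=C8 alkene and C6 as a secondary chloride.
2. 36 ⇐ ester (C1–O–C3) of hydroxy amide 35 with (2S)-4-chloro-2-methylpentanoic acid 6. 35 ⇐ amide (N27–C28) of amine 33 with (S)-2-hydroxypentanoic acid 34.
3. 33 ⇐ Julia–Kocienski olefination (C16=C17) of sulfone 12 (C7–C16) with enal 29 (C17–C26). 29 ⇐ syn-hydroalkylation of alkynoate 16 by the borane of alkene 25. 25 ⇐ anti-hydroxyallylation of aldehyde 20.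
4. Enabling feature: C6 lies γ to the lactone carbonyl C3 (O=C3–C4–C5–C6, with the C4 methyl stereocentre in between), so a C6 chloride is a γ-chloro ester whose carbonyl can hold the C6 centre on nickel. C7 opens the unfunctionalised octamethylene run C7–C14, which can be carried as an inert terminal alkene.

Key step: step 20

Remark: ring atoms are numbered C1 (CH bearing n-propyl), O2, C3 (lactone C=O), C4 to C26 along the carbon chain, N27, C28 (amide C=O), and these locants are used for all intermediates. Compounds 8, 17, 21 and 34 are taken as commercial (34 is otherwise available from L-norvaline by diazotisation with retention). Compounds 5, 6, 36 and 37 are C6 epimer mixtures and are drawn without configuration at that carbon.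

**Route**

Step 1
Reactants: 1 (4R)-4-benzyl-3-propanoyl-1,3-oxazolidin-2-one; 2 3-bromoprop-1-ene (allyl bromide)
Product: 4 (4R)-4-benzyl-3-[(2S)-2-methylpent-4-enoyl]-1,3-oxazolidin-2-one, via sodium enolate 3 (not isolated)
Conditions: NaN(SiMe3)2, THF, −78 °C; then 2, −78 → −40 °C
Reagents that add atoms: none
Why: Evans alkylation, in which the chelated sodium Z-enolate is allylated on the face opposite the benzyl group, which should set C4 as S.

Step 2
Reactants: 4 (4R)-4-benzyl-3-[(2S)-2-methylpent-4-enoyl]-1,3-oxazolidin-2-one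
Product: 5 (4R)-4-benzyl-3-[(2S,4RS)-4-chloro-2-methylpentanoyl]-1,3-oxazolidin-2-one
Conditions: Co(BF4)2·6H2O (cat.), potassium 2-[(3,5-di-tert-butyl-2-hydroxybenzylidene)amino]-2,2-diphenylacetate (ligand, cat.), t-BuOOH (cat.), PhSiH3, TsCl, EtOH, rt
Reagents that add atoms: 4-methylbenzenesulfonyl chloride (TsCl), Cc1ccc(cc1)S(=O)(=O)Cl
Why: Cobalt-hydride hydrogen-atom-transfer hydrochlorination is Markovnikov selective and should give the secondary C6 chloride as an epimer mixture, which is acceptable because the key step is stereoconvergent at C6.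

Step 3
Reactants: 5 (4R)-4-benzyl-3-[(2S,4RS)-4-chloro-2-methylpentanoyl]-1,3-oxazolidin-2-one
Product: 6 (2S,4RS)-4-chloro-2-methylpentanoic acid
Conditions: LiOH, H2O2, THF/H2O, 0 °C; then Na2SO3; then aq. HCl
Reagents that add atoms: hydrogen peroxide, OO
Why: Hydroperoxide cleaves the exocyclic imide carbonyl selectively (standard auxiliary removal) and at 0 °C should neither epimerise C4 nor displace the secondary chloride.

Step 4
Reactants: 7 7-bromohept-1-ene; 8 (2S)-3-bromo-2-methylpropan-1-ol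
Product: 10 (2R)-2-methyldec-9-en-1-ol, via Grignard reagent 9 (not isolated)
Conditions: Mg, THF (7 → 9, excess); then 8, Li2CuCl4 (cat.), THF, −78 → 0 °C; aq. NH4Cl
Reagents that add atoms: none
Why: Copper-catalysed sp3–sp3 Grignard cross-coupling at the primary bromide, in which one equivalent of 9 only deprotonates the hydroxyl and the C15 stereocentre taken from 8 is untouched (S becomes R only by the priority switch).

Step 5
Reactants: 10 (2R)-2-methyldec-9-en-1-ol
Product: 11 5-{[(2R)-2-methyldec-9-en-1-yl]sulfanyl}-1-phenyl-1H-tetrazole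
Conditions: PPh3, DIAD, 1-phenyl-1H-tetrazole-5-thiol, THF, 0 °C → rt
Reagents that add atoms: 1-phenyl-1H-tetrazole-5-thiol, Sc1nnnn1-c1ccccc1
Why: Mitsunobu thioetherification of the primary alcohol, which does not involve the C15 stereocentre.

Step 6
Reactants: 11 5-{[(2R)-2-methyldec-9-en-1-yl]sulfanyl}-1-phenyl-1H-tetrazole
Product: 12 5-{[(2R)-2-methyldec-9-en-1-yl]sulfonyl}-1-phenyl-1H-tetrazole
Conditions: (NH4)6Mo7O24·4H2O (cat.), H2O2 (30% aq.), EtOH, 0 °C → rt
Reagents that add atoms: hydrogen peroxide, OO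
Why: Molybdate-catalysed oxidation of sulfide to sulfone, under which the isolated terminal alkene should not be epoxidised.

Step 7
Reactants: 13 3-methoxyprop-1-yne; 14 methyl chloroformate
Product: 16 methyl 4-methoxybut-2-ynoate, via lithium acetylide 15 (not isolated)
Conditions: n-BuLi, THF, −78 °C; then 14, −78 → 0 °C
Reagents that add atoms: none
Why: Deprotonation of the terminal alkyne and C-acylation of the acetylide by the chloroformate.

Step 8
Reactants: 17 ethyl (3S)-4-chloro-3-hydroxybutanoate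
Product: 18 ethyl (3S)-4-azido-3-hydroxybutanoate
Conditions: NaN3, DMF, 85 °C
Reagents that add atoms: sodium azide, [Na+].[N-]=[N+]=[N-]
Why: SN2 displacement of the primary chloride by azide (directly or through the epoxide, which reopens at the same carbon), so the C25 stereocentre is kept.

Step 9
Reactants: 18 ethyl (3S)-4-azido-3-hydroxybutanoate
Product: 19 ethyl (3S)-4-azido-3-[(tert-butyldimethylsilyl)oxy]butanoate
Conditions: TBSCl, imidazole, DMF, rt
Reagents that add atoms: tert-butyldimethylsilyl chloride (TBSCl), CC(C)(C)[Si](C)(C)Cl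
Why: Standard silylation of the secondary alcohol.

Step 10
Reactants: 19 ethyl (3S)-4-azido-3-[(tert-butyldimethylsilyl)oxy]butanoate
Product: 20 (3S)-4-azido-3-[(tert-butyldimethylsilyl)oxy]butanal
Conditions: i-Bu2AlH, CH2Cl2, −78 °C; aq. KNaC4H4O6
Reagents that add atoms: none
Why: Low-temperature partial reduction of the ester stops at the aluminium hemiacetal, and azide and silyl ether should survive.

Step 11
Reactants: 20 (3S)-4-azido-3-[(tert-butyldimethylsilyl)oxy]butanal; 21 4,4,5,5-tetramethyl-2-(propa-1,2-dien-1-yl)-1,3,2-dioxaborolane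
Product: 24 (3R,4S,6S)-7-azido-6-[(tert-butyldimethylsilyl)oxy]hept-1-ene-3,4-diol, via allylborane 22 (not isolated), via borinate adduct 23 (not isolated)
Conditions: (+)-Ipc2BH [from (−)-α-pinene], THF, 0 °C → rt (with 21); then 20, −78 °C; then aq. NaOH, H2O2, 0 °C → rt
Reagents that add atoms: hydrogen peroxide, OO
Why: Hydroboration of the allene gives the (E)-γ-boryl allylborane, which adds to the aldehyde through a chair six-membered transition state (E geometry gives anti, the isopinocampheyl groups choose the aldehyde face by reagent control), and stereoretentive C–B oxidation should give the 22,23-anti diol with 22R and 23S.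

Step 12
Reactants: 24 (3R,4S,6S)-7-azido-6-[(tert-butyldimethylsilyl)oxy]hept-1-ene-3,4-diol
Product: 25 (3R,4S,6S)-7-azido-3,4,6-tris[(tert-butyldimethylsilyl)oxy]hept-1-ene
Conditions: TBSOTf, 2,6-lutidine, CH2Cl2, −78 → 0 °C
Reagents that add atoms: tert-butyldimethylsilyl trifluoromethanesulfonate (TBSOTf), CC(C)(C)[Si](C)(C)OS(=O)(=O)C(F)(F)F
Why: The silyl triflate with lutidine silylates both hindered secondary hydroxyls.

Step 13
Reactants: 25 (3R,4S,6S)-7-azido-3,4,6-tris[(tert-butyldimethylsilyl)oxy]hept-1-ene; 16 methyl 4-methoxybut-2-ynoate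
Product: 27 methyl (2Z,6R,7S,9S)-10-azido-6,7,9-tris[(tert-butyldimethylsilyl)oxy]-3-(methoxymethyl)dec-2-enoate, via alkylborane 26 (not isolated)
Conditions: 9-BBN dimer, THF, rt; then 16, CuOAc (cat.), P(OPh)3 (cat.), KOt-Bu (cat.), t-BuOH, 1,4-dioxane, 40 °C
Reagents that add atoms: none
Why: 9-BBN hydroborates the terminal alkene anti-Markovnikov, and the copper-catalysed conjugate addition of the alkylborane to the alkynoate is a syn hydroalkylation (syn carbocupration, then protonation with retention), which should place C20 trans and the methoxymethyl group cis to the ester (18Z).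

Step 14
Reactants: 27 methyl (2Z,6R,7S,9S)-10-azido-6,7,9-tris[(tert-butyldimethylsilyl)oxy]-3-(methoxymethyl)dec-2-enoate
Product: 28 (2Z,6R,7S,9S)-10-azido-6,7,9-tris[(tert-butyldimethylsilyl)oxy]-3-(methoxymethyl)dec-2-en-1-ol
Conditions: i-Bu2AlH, CH2Cl2, −78 °C; aq. KNaC4H4O6
Reagents that add atoms: none
Why: 1,2-Reduction of the enoate to the allylic alcohol at low temperature should keep the alkene geometry and the azide.

Step 15
Reactants: 28 (2Z,6R,7S,9S)-10-azido-6,7,9-tris[(tert-butyldimethylsilyl)oxy]-3-(methoxymethyl)dec-2-en-1-ol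
Product: 29 (2Z,6R,7S,9S)-10-azido-6,7,9-tris[(tert-butyldimethylsilyl)oxy]-3-(methoxymethyl)dec-2-enal
Conditions: MnO2, CH2Cl2, rt
Reagents that add atoms: none
Why: Chemoselective allylic oxidation to the enal under neutral conditions that should retain the alkene geometry.

Step 16
Reactants: 12 5-{[(2R)-2-methyldec-9-en-1-yl]sulfonyl}-1-phenyl-1H-tetrazole; 29 (2Z,6R,7S,9S)-10-azido-6,7,9-tris[(tert-butyldimethylsilyl)oxy]-3-(methoxymethyl)dec-2-enal
Product: 31 (2S,4S,5R,8Z,10E,12R)-1-azido-2,4,5-tris[(tert-butyldimethylsilyl)oxy]-8-(methoxymethyl)-12-methylicosa-8,10,19-triene, via sulfonyl carbanion 30 (not isolated)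
Conditions: KN(SiMe3)2, 1,2-dimethoxyethane, −60 °C; then 29, −60 °C → rt; aq. NH4Cl
Reagents that add atoms: none
Why: Julia–Kocienski olefination (addition of the metallated tetrazolyl sulfone, Smiles rearrangement, anti elimination of SO2 and tetrazolate) should give the 16E alkene without touching C15.

Step 17
Reactants: 31 (2S,4S,5R,8Z,10E,12R)-1-azido-2,4,5-tris[(tert-butyldimethylsilyl)oxy]-8-(methoxymethyl)-12-methylicosa-8,10,19-triene
Product: 33 (2S,4S,5R,8Z,10E,12R)-2,4,5-tris[(tert-butyldimethylsilyl)oxy]-8-(methoxymethyl)-12-methylicosa-8,10,19-trien-1-amine, via iminophosphorane 32 (not isolated)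
Conditions: PPh3, THF, rt; then H2O, 50 °C
Reagents that add atoms: none
Why: Staudinger reduction of the azide, which is compatible with the triene and the silyl ethers.

Step 18
Reactants: 33 (2S,4S,5R,8Z,10E,12R)-2,4,5-tris[(tert-butyldimethylsilyl)oxy]-8-(methoxymethyl)-12-methylicosa-8,10,19-trien-1-amine; 34 (2S)-2-hydroxypentanoic acid
Product: 35 (2S)-N-[(2S,4S,5R,8Z,10E,12R)-2,4,5-tris[(tert-butyldimethylsilyl)oxy]-8-(methoxymethyl)-12-methylicosa-8,10,19-trien-1-yl]-2-hydroxypentanamide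
Conditions: EDC·HCl, HOBt, i-Pr2NEt, CH2Cl2, 0 °C → rt
Reagents that add atoms: none
Why: Carbodiimide/HOBt amide coupling, in which the amine far outruns the α-hydroxyl so that 34 needs no protection and C1 (chiral pool) should not epimerise.

Step 19
Reactants: 35 (2S)-N-[(2S,4S,5R,8Z,10E,12R)-2,4,5-tris[(tert-butyldimethylsilyl)oxy]-8-(methoxymethyl)-12-methylicosa-8,10,19-trien-1-yl]-2-hydroxypentanamide; 6 (2S,4RS)-4-chloro-2-methylpentanoic acid
Product: 36 (2S)-1-{[(2S,4S,5R,8Z,10E,12R)-2,4,5-tris[(tert-butyldimethylsilyl)oxy]-8-(methoxymethyl)-12-methylicosa-8,10,19-trien-1-yl]amino}-1-oxopentan-2-yl (2S,4RS)-4-chloro-2-methylpentanoate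
Conditions: DIC, DMAP (cat.), CH2Cl2, 0 °C → rt
Reagents that add atoms: none
Why: Steglich esterification of the secondary C1 hydroxyl, run cold to limit epimerisation of C4 in the activated acid.

Step 20
Reactants: 36 (2S)-1-{[(2S,4S,5R,8Z,10E,12R)-2,4,5-tris[(tert-butyldimethylsilyl)oxy]-8-(methoxymethyl)-12-methylicosa-8,10,19-trien-1-yl]amino}-1-oxopentan-2-yl (2S,4RS)-4-chloro-2-methylpentanoate
Product: 38 (2S,6S,8S,9R,12Z,14E,16R,25R,27S)-6,8,9-tris[(tert-butyldimethylsilyl)oxy]-12-(methoxymethyl)-16,25,27-trimethyl-2-propyl-1-oxa-4-azacyclooctacosa-12,14-diene-3,28-dione, via alkylborane 37 (not isolated)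
Conditions: 9-BBN dimer, THF, rt; then slow addition to NiBr2·diglyme, (R,R)-N,N′-dimethyl-1,2-diphenylethane-1,2-diamine (enantiomer to be matched on a model γ-chloro ester), KOt-Bu, i-BuOH, i-Pr2O/1,4-dioxane, rt, high dilution
Reagents that add atoms: none
Why: Proposed new method: 9-BBN should add only to the monosubstituted C7=C8 alkene of 36, and the alkoxide-activated borate of 37 should pass its primary C7 alkyl group to a chiral monovalent nickel–diamine complex, which abstracts chlorine from C6, recaptures the planar C6 radical and forms the C6–C7 bond by reductive elimination from trivalent nickel. The closest known reactions are the nickel/diamine-catalysed stereoconvergent Suzuki coupling of racemic γ-chloro amides (and other unactivated secondary alkyl chlorides) with primary alkyl-9-BBN reagents and the B-alkyl Suzuki–Miyaura macrocyclisation; new here are the ester as the directing carbonyl and the ring-forming C(sp3)–C(sp3) version. The 28-membered ring (the only ring) is closed end to end by this cross-coupling under high dilution with slow addition of 37 to the catalyst. The new C6 stereocentre (R) is set by the catalyst: both C6 epimers of 36 funnel into one radical, the lactone carbonyl oxygen holds it on the chiral nickel centre through a six-membered O=C3–C4–C5–C6–Ni chelate, and the ligand enantiomer is chosen to match the 4,6-anti bias of the C4 methyl group in that chelate. The step needs chemoselective hydroboration (secured by the steric demand of 9-BBN and the lower reactivity of the conjugated, more substituted diene), ring closure over oligomerisation (dilution) and coupling over β-hydride elimination (diamine ligand, room temperature), and it leaves the existing stereocentres untouched.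

Step 21
Reactants: 38 (2S,6S,8S,9R,12Z,14E,16R,25R,27S)-6,8,9-tris[(tert-butyldimethylsilyl)oxy]-12-(methoxymethyl)-16,25,27-trimethyl-2-propyl-1-oxa-4-azacyclooctacosa-12,14-diene-3,28-dione
Product: 39 (2S,6S,8S,9R,12Z,14E,16R,25R,27S)-6,8,9-trihydroxy-12-(methoxymethyl)-16,25,27-trimethyl-2-propyl-1-oxa-4-azacyclooctacosa-12,14-diene-3,28-dione (CNP0511044.1)
Conditions: HF·pyridine, pyridine, THF, 0 °C → rt
Reagents that add atoms: none
Why: Buffered fluoride desilylation should remove the three silyl ethers while leaving the lactone, the amide and the dienyl methyl ether intact.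

**Compound list**

1 | (4R)-4-benzyl-3-propanoyl-1,3-oxazolidin-2-one | CCC(=O)N1[C@H](Cc2ccccc2)COC1=O | starting material
2 | 3-bromoprop-1-ene (allyl bromide) | C=CCBr | starting material
3 | sodium (Z)-enolate of 1 | C/C=C(\[O-])N1[C@H](Cc2ccccc2)COC1=O.[Na+] | intermediate
4 | (4R)-4-benzyl-3-[(2S)-2-methylpent-4-enoyl]-1,3-oxazolidin-2-one | C=CC[C@H](C)C(=O)N1[C@H](Cc2ccccc2)COC1=O | intermediate
5 | (4R)-4-benzyl-3-[(2S,4RS)-4-chloro-2-methylpentanoyl]-1,3-oxazolidin-2-one | CC(Cl)C[C@H](C)C(=O)N1[C@H](Cc2ccccc2)COC1=O | intermediate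
6 | (2S,4RS)-4-chloro-2-methylpentanoic acid | CC(Cl)C[C@H](C)C(=O)O | intermediate
7 | 7-bromohept-1-ene | C=CCCCCCBr | starting material
8 | (2S)-3-bromo-2-methylpropan-1-ol | BrC[C@@H](C)CO | starting material
9 | hept-6-en-1-ylmagnesium bromide | C=CCCCCC[Mg]Br | intermediate
10 | (2R)-2-methyldec-9-en-1-ol | C=CCCCCCC[C@@H](C)CO | intermediate
11 | 5-{[(2R)-2-methyldec-9-en-1-yl]sulfanyl}-1-phenyl-1H-tetrazole | C=CCCCCCC[C@@H](C)CSc1nnnn1-c1ccccc1 | intermediate
12 | 5-{[(2R)-2-methyldec-9-en-1-yl]sulfonyl}-1-phenyl-1H-tetrazole | C=CCCCCCC[C@@H](C)CS(=O)(=O)c1nnnn1-c1ccccc1 | intermediate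
13 | 3-methoxyprop-1-yne | COCC#C | starting material
14 | methyl chloroformate | COC(=O)Cl | starting material
15 | lithium 3-methoxyprop-1-yn-1-ide | [Li+].[C-]#CCOC | intermediate
16 | methyl 4-methoxybut-2-ynoate | COCC#CC(=O)OC | intermediate
17 | ethyl (3S)-4-chloro-3-hydroxybutanoate | CCOC(=O)C[C@H](O)CCl | starting material
18 | ethyl (3S)-4-azido-3-hydroxybutanoate | CCOC(=O)C[C@H](O)CN=[N+]=[N-] | intermediate
19 | ethyl (3S)-4-azido-3-[(tert-butyldimethylsilyl)oxy]butanoate | CCOC(=O)C[C@H](O[Si](C)(C)C(C)(C)C)CN=[N+]=[N-] | intermediate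
20 | (3S)-4-azido-3-[(tert-butyldimethylsilyl)oxy]butanal | O=CC[C@H](O[Si](C)(C)C(C)(C)C)CN=[N+]=[N-] | intermediate
21 | 4,4,5,5-tetramethyl-2-(propa-1,2-dien-1-yl)-1,3,2-dioxaborolane | C=C=CB1OC(C)(C)C(C)(C)O1 | starting material
22 | [(2E)-3-(4,4,5,5-tetramethyl-1,3,2-dioxaborolan-2-yl)prop-2-en-1-yl]di(isopinocampheyl)borane, isopinocampheyl groups from (−)-α-pinene | CC1(C)OB(/C=C/CB([C@H]2C[C@H]3C[C@@H]([C@@H]2C)C3(C)C)[C@H]2C[C@H]3C[C@@H]([C@@H]2C)C3(C)C)OC1(C)C | intermediate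
23 | di(isopinocampheyl)borinate of (3R,4S,6S)-7-azido-6-[(tert-butyldimethylsilyl)oxy]-3-(4,4,5,5-tetramethyl-1,3,2-dioxaborolan-2-yl)hept-1-en-4-ol | C=C[C@@H](B1OC(C)(C)C(C)(C)O1)[C@@H](OB([C@H]2C[C@H]3C[C@@H]([C@@H]2C)C3(C)C)[C@H]2C[C@H]3C[C@@H]([C@@H]2C)C3(C)C)C[C@H](O[Si](C)(C)C(C)(C)C)CN=[N+]=[N-] | intermediate
24 | (3R,4S,6S)-7-azido-6-[(tert-butyldimethylsilyl)oxy]hept-1-ene-3,4-diol | C=C[C@@H](O)[C@@H](O)C[C@H](O[Si](C)(C)C(C)(C)C)CN=[N+]=[N-] | intermediate
25 | (3R,4S,6S)-7-azido-3,4,6-tris[(tert-butyldimethylsilyl)oxy]hept-1-ene | C=C[C@@H](O[Si](C)(C)C(C)(C)C)[C@@H](O[Si](C)(C)C(C)(C)C)C[C@H](O[Si](C)(C)C(C)(C)C)CN=[N+]=[N-] | intermediate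
26 | 9-[(3R,4S,6S)-7-azido-3,4,6-tris[(tert-butyldimethylsilyl)oxy]heptyl]-9-borabicyclo[3.3.1]nonane | C1CCC2CCCC1B2CC[C@@H](O[Si](C)(C)C(C)(C)C)[C@@H](O[Si](C)(C)C(C)(C)C)C[C@H](O[Si](C)(C)C(C)(C)C)CN=[N+]=[N-] | intermediate
27 | methyl (2Z,6R,7S,9S)-10-azido-6,7,9-tris[(tert-butyldimethylsilyl)oxy]-3-(methoxymethyl)dec-2-enoate | COC(=O)/C=C(\COC)CC[C@@H](O[Si](C)(C)C(C)(C)C)[C@@H](O[Si](C)(C)C(C)(C)C)C[C@H](O[Si](C)(C)C(C)(C)C)CN=[N+]=[N-] | intermediate
28 | (2Z,6R,7S,9S)-10-azido-6,7,9-tris[(tert-butyldimethylsilyl)oxy]-3-(methoxymethyl)dec-2-en-1-ol | OC/C=C(\COC)CC[C@@H](O[Si](C)(C)C(C)(C)C)[C@@H](O[Si](C)(C)C(C)(C)C)C[C@H](O[Si](C)(C)C(C)(C)C)CN=[N+]=[N-] | intermediate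
29 | (2Z,6R,7S,9S)-10-azido-6,7,9-tris[(tert-butyldimethylsilyl)oxy]-3-(methoxymethyl)dec-2-enal | O=C/C=C(\COC)CC[C@@H](O[Si](C)(C)C(C)(C)C)[C@@H](O[Si](C)(C)C(C)(C)C)C[C@H](O[Si](C)(C)C(C)(C)C)CN=[N+]=[N-] | intermediate
30 | potassium salt of the α-sulfonyl carbanion of 12 | [K+].C=CCCCCCC[C@@H](C)[CH-]S(=O)(=O)c1nnnn1-c1ccccc1 | intermediate
31 | (2S,4S,5R,8Z,10E,12R)-1-azido-2,4,5-tris[(tert-butyldimethylsilyl)oxy]-8-(methoxymethyl)-12-methylicosa-8,10,19-triene | C=CCCCCCC[C@@H](C)/C=C/C=C(\COC)CC[C@@H](O[Si](C)(C)C(C)(C)C)[C@@H](O[Si](C)(C)C(C)(C)C)C[C@H](O[Si](C)(C)C(C)(C)C)CN=[N+]=[N-] | intermediate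
32 | N-(triphenyl-λ5-phosphanylidene) derivative (iminophosphorane) of amine 33 | C=CCCCCCC[C@@H](C)/C=C/C=C(\COC)CC[C@@H](O[Si](C)(C)C(C)(C)C)[C@@H](O[Si](C)(C)C(C)(C)C)C[C@H](O[Si](C)(C)C(C)(C)C)CN=P(c1ccccc1)(c1ccccc1)c1ccccc1 | intermediate
33 | (2S,4S,5R,8Z,10E,12R)-2,4,5-tris[(tert-butyldimethylsilyl)oxy]-8-(methoxymethyl)-12-methylicosa-8,10,19-trien-1-amine | C=CCCCCCC[C@@H](C)/C=C/C=C(\COC)CC[C@@H](O[Si](C)(C)C(C)(C)C)[C@@H](O[Si](C)(C)C(C)(C)C)C[C@H](O[Si](C)(C)C(C)(C)C)CN | intermediate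
34 | (2S)-2-hydroxypentanoic acid | CCC[C@H](O)C(=O)O | starting material
35 | (2S)-N-[(2S,4S,5R,8Z,10E,12R)-2,4,5-tris[(tert-butyldimethylsilyl)oxy]-8-(methoxymethyl)-12-methylicosa-8,10,19-trien-1-yl]-2-hydroxypentanamide | C=CCCCCCC[C@@H](C)/C=C/C=C(\COC)CC[C@@H](O[Si](C)(C)C(C)(C)C)[C@@H](O[Si](C)(C)C(C)(C)C)C[C@H](O[Si](C)(C)C(C)(C)C)CNC(=O)[C@@H](O)CCC | intermediate
36 | (2S)-1-{[(2S,4S,5R,8Z,10E,12R)-2,4,5-tris[(tert-butyldimethylsilyl)oxy]-8-(methoxymethyl)-12-methylicosa-8,10,19-trien-1-yl]amino}-1-oxopentan-2-yl (2S,4RS)-4-chloro-2-methylpentanoate | C=CCCCCCC[C@@H](C)/C=C/C=C(\COC)CC[C@@H](O[Si](C)(C)C(C)(C)C)[C@@H](O[Si](C)(C)C(C)(C)C)C[C@H](O[Si](C)(C)C(C)(C)C)CNC(=O)[C@H](CCC)OC(=O)[C@@H](C)CC(C)Cl | intermediate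
37 | B-alkyl-9-borabicyclo[3.3.1]nonane from 36 (boron on C7) | C1CCC2CCCC1B2CCCCCCCC[C@@H](C)/C=C/C=C(\COC)CC[C@@H](O[Si](C)(C)C(C)(C)C)[C@@H](O[Si](C)(C)C(C)(C)C)C[C@H](O[Si](C)(C)C(C)(C)C)CNC(=O)[C@H](CCC)OC(=O)[C@@H](C)CC(C)Cl | intermediate
38 | (2S,6S,8S,9R,12Z,14E,16R,25R,27S)-6,8,9-tris[(tert-butyldimethylsilyl)oxy]-12-(methoxymethyl)-16,25,27-trimethyl-2-propyl-1-oxa-4-azacyclooctacosa-12,14-diene-3,28-dione | CCC[C@@H]1OC(=O)[C@@H](C)C[C@H](C)CCCCCCCC[C@@H](C)/C=C/C=C(\COC)CC[C@@H](O[Si](C)(C)C(C)(C)C)[C@@H](O[Si](C)(C)C(C)(C)C)C[C@H](O[Si](C)(C)C(C)(C)C)CNC1=O | intermediate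
39 | (2S,6S,8S,9R,12Z,14E,16R,25R,27S)-6,8,9-trihydroxy-12-(methoxymethyl)-16,25,27-trimethyl-2-propyl-1-oxa-4-azacyclooctacosa-12,14-diene-3,28-dione (CNP0511044.1) | CCC[C@@H]1OC(=O)[C@@H](C)C[C@H](C)CCCCCCCC[C@@H](C)/C=C/C=C(\COC)CC[C@@H](O)[C@@H](O)C[C@H](O)CNC1=O | target

**Step count and risks**

Total step count: 21. Longest linear sequence: 14 steps (steps 8 to 21, from 17).

Steps most likely to fail:

1. Step 20 (Proposed new method). The alkylnickel intermediate may be lost to β-hydride elimination or protodemetalation, and open-chain oligomers may form faster than the 28-membered ring. The C6 radical may escape catalyst control because the ester is a weaker director than an amide (poor facial selectivity at C6), or it may add to the diene. Alkoxide may also attack the C1 ester. Fallback (known chemistry; sets out from 1 and 35, returns at 38): imide 1 is alkylated as in step 1 but with 2,3-dibromoprop-1-ene to give (4R)-4-benzyl-3-[(2S)-4-bromo-2-methylpent-4-enoyl]-1,3-oxazolidin-2-one F1, which LiOH/H2O2 cleaves to (2S)-4-bromo-2-methylpent-4-enoic acid F2. Esterification of 35 with F2 (DIC, DMAP) gives the seco vinyl bromide F3. 9-BBN hydroboration of its terminal alkene gives the B-alkyl borane F4, and a B-alkyl Suzuki–Miyaura macrocyclisation (Pd(dppf)Cl2, AsPh3, Cs2CO3, DMF/THF/H2O, high dilution) closes the same C6–C7 bond as an sp2–sp3 bond to give the 6-methylidene macrocycle F5. Hydrogenation of its 1,1-disubstituted alkene with RhCl(PPh3)3/H2, which should spare the more substituted conjugated diene, then gives 38; this fallback does not control C6, so the C6 epimers would be separated by chromatography.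

2. Step 13. The alkenylcopper intermediate may isomerise through the allenoate, which would erode the syn relationship and give a mixture at C18=C19, and hydroboration next to the two silyloxy groups may be slow. Fallback (sets out from 25 through borane 26, returns at 27): methyl 4-methoxy-3-oxobutanoate is triflated under non-chelating conditions (Tf2O, aq. Me4NOH) to methyl (2E)-4-methoxy-3-{[(trifluoromethyl)sulfonyl]oxy}but-2-enoate F6, and borane 26 is coupled with F6 by a stereoretentive B-alkyl Suzuki–Miyaura reaction (Pd(dppf)Cl2, K3PO4, DMF/THF) to give 27.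

3. Step 16. E selectivity at C16=C17 may erode with the conjugated aldehyde, and the base may deprotonate the enal at its γ-positions or isomerise it. Fallback (sets out from 28 and 10, returns at 31): 28 is converted by an Appel reaction (CBr4, PPh3) into (2Z,6R,7S,9S)-10-azido-1-bromo-6,7,9-tris[(tert-butyldimethylsilyl)oxy]-3-(methoxymethyl)dec-2-ene F7 and then by a Michaelis–Becker reaction (NaP(O)(OEt)2, THF) into the diethyl allylic phosphonate F8. Alcohol 10 is oxidised with Dess–Martin periodinane to (2R)-2-methyldec-9-enal F9. Deprotonation of F8 with LiN(SiMe3)2 at −78 °C and addition of F9 (E-selective Horner–Wadsworth–Emmons olefination with the roles of the two fragments reversed) gives 31.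

Further compounds
F1 | step 20 | (4R)-4-benzyl-3-[(2S)-4-bromo-2-methylpent-4-enoyl]-1,3-oxazolidin-2-one | C=C(Br)C[C@H](C)C(=O)N1[C@H](Cc2ccccc2)COC1=O
F2 | step 20 | (2S)-4-bromo-2-methylpent-4-enoic acid | C=C(Br)C[C@H](C)C(=O)O
F3 | step 20 | (2S)-1-{[(2S,4S,5R,8Z,10E,12R)-2,4,5-tris[(tert-butyldimethylsilyl)oxy]-8-(methoxymethyl)-12-methylicosa-8,10,19-trien-1-yl]amino}-1-oxopentan-2-yl (2S)-4-bromo-2-methylpent-4-enoate | C=CCCCCCC[C@@H](C)/C=C/C=C(\COC)CC[C@@H](O[Si](C)(C)C(C)(C)C)[C@@H](O[Si](C)(C)C(C)(C)C)C[C@H](O[Si](C)(C)C(C)(C)C)CNC(=O)[C@H](CCC)OC(=O)[C@@H](C)CC(Br)=C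
F4 | step 20 | B-alkyl-9-borabicyclo[3.3.1]nonane from F3 (boron on C7) | C1CCC2CCCC1B2CCCCCCCC[C@@H](C)/C=C/C=C(\COC)CC[C@@H](O[Si](C)(C)C(C)(C)C)[C@@H](O[Si](C)(C)C(C)(C)C)C[C@H](O[Si](C)(C)C(C)(C)C)CNC(=O)[C@H](CCC)OC(=O)[C@@H](C)CC(Br)=C
F5 | step 20 | (2S,6S,8S,9R,12Z,14E,16R,27S)-6,8,9-tris[(tert-butyldimethylsilyl)oxy]-12-(methoxymethyl)-16,27-dimethyl-25-methylidene-2-propyl-1-oxa-4-azacyclooctacosa-12,14-diene-3,28-dione | CCC[C@@H]1OC(=O)[C@@H](C)CC(=C)CCCCCCCC[C@@H](C)/C=C/C=C(\COC)CC[C@@H](O[Si](C)(C)C(C)(C)C)[C@@H](O[Si](C)(C)C(C)(C)C)C[C@H](O[Si](C)(C)C(C)(C)C)CNC1=O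
F6 | step 13 | methyl (2E)-4-methoxy-3-{[(trifluoromethyl)sulfonyl]oxy}but-2-enoate | COC(=O)/C=C(\COC)OS(=O)(=O)C(F)(F)F
F7 | step 16 | (2Z,6R,7S,9S)-10-azido-1-bromo-6,7,9-tris[(tert-butyldimethylsilyl)oxy]-3-(methoxymethyl)dec-2-ene | BrC/C=C(\COC)CC[C@@H](O[Si](C)(C)C(C)(C)C)[C@@H](O[Si](C)(C)C(C)(C)C)C[C@H](O[Si](C)(C)C(C)(C)C)CN=[N+]=[N-]
F8 | step 16 | diethyl [(2Z,6R,7S,9S)-10-azido-6,7,9-tris[(tert-butyldimethylsilyl)oxy]-3-(methoxymethyl)dec-2-en-1-yl]phosphonate | CCOP(=O)(OCC)C/C=C(\COC)CC[C@@H](O[Si](C)(C)C(C)(C)C)[C@@H](O[Si](C)(C)C(C)(C)C)C[C@H](O[Si](C)(C)C(C)(C)C)CN=[N+]=[N-]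
F9 | step 16 | (2R)-2-methyldec-9-enal | C=CCCCCCC[C@@H](C)C=O
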